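The slowness of the elm flask lies in its first minutes: target and isomer of the product together stand at 88.6 % of the solid substrate charged at 1.00 min, at 99.2 % at 1.50 min, and then stop rising.

| setting | elm | oak | flask |
|---|---|---|---|
| solid substrate | 0.010 M | 0.0050 M | 0.010 M |
| gas | 3.8 mM (held) | 3.8 mM (held) | 3.8 mM (held) |
| remark | the very flask that is asked about, followed so far | run made earlier |  |
| time |  |  | 5.0 min |

elm run (percent of the solid substrate charged)

| time / min | target / % | isomer of the product / % |
|---|---|---|
| 0.167 | 5.8 | 1.9 |
| 0.417 | 20.5 | 11.1 |
| 0.667 | 35.8 | 20.6 |
| 1.00 | 55.1 | 33.5 |
| 1.50 | 58.4 | 40.8 |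
| 2.00 | 57.9 | 41.2 |
| 2.50 | 59.3 | 41.9 |

oak run (percent of the solid substrate charged)

| time / s | target / % | isomer of the product / % |
|---|---|---|
| 10.0 | 12.9 | 4.0 |
| 20.0 | 33.0 | 13.9 |
| 30.0 | 52.7 | 27.2 |
| 50.0 | 59.2 | 40.5 |
| 80.0 | 58.4 | 41.4 |
| 90.0 | 59.0 | 40.0 |
| 120 | 58.7 | 42.2 |

(readings scatter by 0.5 percentage points)

1. why nothing more happens at 5.0 min, or that something still does (for what has run out or reacted, a solid counts together with what of it has only dissolved) (forward and back rates have come level / it is still moving / all of the solid substrate has reacted)
2. how much target there is at 5.0 min, in percent of the solid substrate charged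
3. how much isomer of the product there is at 5.0 min, in percent of the solid substrate charged

- solid substrate is a solid; its amount is given per volume of the solution
- at the start none of partner is dissolved
- what may be going on: solid substrate <-> dissolved substrate; dissolved substrate + partner -> target; target <-> isomer of the product; gas <-> partner; partner -> decomposed reagent
- at the start none of the solid substrate is in solution
- what has only dissolved of solid substrate counts as not reacted
- the reaction counts as stopped when no species that holds the solid substrate changes by six tenths of a point or more over the second half of the time

Follow one molecule of solid substrate: it dissolves, meets partner, becomes target, and may then pass to and fro between target and isomer of the product. The last elm reading gives 58.6 %: this is the target share, the chance of finding such a molecule as target once target and isomer of the product stand still. It is the equilibrium fraction, read with the scatter of the readings. The last reading of the oak run, with 0.0050 M of solid substrate, gives 58.2 %. With the pair at 101 % of the charge in the elm run, my own reckoning takes the charge as through and gives 58.6 % target and 41.4 % isomer of the product at 5.0 min.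

The forecast says all of the solid substrate has reacted, with 58.7 % target and 41.2 % isomer of the product, on the ground that “Nothing changes beyond scatter from 1.5 to 2.5 min”.

The flask gives this: all of the solid substrate has reacted, with 58.8 % target and 41.2 % isomer of the product.

    solid substrate ⇌ dissolved substrate, rate k1*(cs1 - [dissolved substrate]) while solid is left; crystals form when [dissolved substrate] > cs1 (solubility = 3.90 mM, k = 0.0568 s⁻¹)
    dissolved substrate + partner → target (k = 51.4 M⁻¹ s⁻¹)
    target ⇌ isomer of the product (K = 0.700, k = 0.0988 s⁻¹)
    gas ⇌ partner, rate k4*(csat - [partner]) (kL = 0.248 s⁻¹)
    partner → decomposed reagent (k = 0.0176 s⁻¹)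

In the flask, target and isomer of the product relax, by that step alone, with a half-life of 2.89 s, far shorter than 5.0 min. Solid substrate, the limiting reagent, stands there at 0 % at 5.00 min. With 0.040 M of solid substrate, the target share again reckons 58.6 % target and 41.4 % isomer of the product, as percentages of that flask's own charge. That flask gives 58.8 % and 41.2 % at 5.0 min, with 0 % of its solid substrate still there, solid or dissolved.

(The readings are simulated from invented constants; scatter was added.)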